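**Retrosynthetic overview**
1. Feature: in ring C (chroman numbering) O1–C2 and the C3–H bond sit on neighbouring carbons, and C2 carries ring B with oxygens at both ortho positions and the para position. Both stereocentres (C2, C3) can therefore be made at once by adding the ring-A C8a–OH across a C2=C3 styrene.
2. Last disconnection: the five O–CH3 bonds of the penta-O-methyl chroman 13 (global demethylation).
3. Key disconnection: O1–C2 and C3–H of 13, back to the achiral E-styrene phenol 12. Ring C is the only ring formed; rings A and B are bought as arenes.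
4. 12 is cut at C4–C4a: Friedel–Crafts allylation with allylic transposition of phenol 6 by allylic alcohol 11.
5. 6 comes from 4-hydroxy-2,6-dimethoxybenzaldehyde and isobutylmagnesium bromide; 11 comes from tri-O-methylated triformylphloroglucinol and the Grignard reagent of 2-bromo-3-methylbut-1-ene.

Key step: step 8

Assumption 1: the sense of induction of the confined acid cannot be derived from first principles, so the catalyst enantiomer that delivers the (2R,3S)-product is assigned from the first run.
Assumption 2: 12 is carried forward as the E isomer (ring B anti to isopropyl), taken to be the main, separable product of step 7. Compounds 4 and 11 are racemic and their carbinol centres are destroyed in steps 3 and 7.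

**Route**

Step 1
Reactants: 1 4-hydroxy-2,6-dimethoxybenzaldehyde
Product: 2 4-[(tert-butyldimethylsilyl)oxy]-2,6-dimethoxybenzaldehyde
Conditions: TBSCl, imidazole, DMF, rt
Reagents that add atoms: tert-butyldimethylsilyl chloride, CC(C)(C)[Si](C)(C)Cl
Why: Imidazole-promoted silyl ether formation masks the only acidic OH, which would otherwise quench the Grignard reagent and turn the aldehyde into an unreactive vinylogous carboxylate.

Step 2
Reactants: 2 4-[(tert-butyldimethylsilyl)oxy]-2,6-dimethoxybenzaldehyde; 3 isobutylmagnesium bromide
Product: 4 rac-1-{4-[(tert-butyldimethylsilyl)oxy]-2,6-dimethoxyphenyl}-3-methylbutan-1-ol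
Conditions: THF, −78 → 0 °C; then H2O
Reagents that add atoms: none
Why: Grignard 1,2-addition to an aryl aldehyde, in which the two ortho methoxy groups chelate magnesium and the low temperature should keep β-hydride reduction minor; the new carbinol centre is racemic and is removed in step 3.

Step 3
Reactants: 4 rac-1-{4-[(tert-butyldimethylsilyl)oxy]-2,6-dimethoxyphenyl}-3-methylbutan-1-ol
Product: 5 1-{4-[(tert-butyldimethylsilyl)oxy]-2,6-dimethoxyphenyl}-3-methylbutan-1-one
Conditions: Dess–Martin periodinane, CH2Cl2, 0 °C → rt
Reagents that add atoms: none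
Why: Dess–Martin oxidation of a secondary benzylic alcohol to the aryl ketone runs under near-neutral conditions that should leave the aryl silyl ether and the electron-rich ring untouched.

Step 4
Reactants: 5 1-{4-[(tert-butyldimethylsilyl)oxy]-2,6-dimethoxyphenyl}-3-methylbutan-1-one
Product: 6 1-(4-hydroxy-2,6-dimethoxyphenyl)-3-methylbutan-1-one
Conditions: n-Bu4NF, AcOH, THF, 0 °C
Reagents that add atoms: none
Why: Fluoride-mediated desilylation buffered with acetic acid should free the phenol without exposing the enolisable ketone to base.

Step 5
Reactants: 7 triformylphloroglucinol (2,4,6-trihydroxybenzene-1,3,5-tricarbaldehyde)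
Product: 8 2,4,6-trimethoxybenzene-1,3,5-tricarbaldehyde
Conditions: Me2SO4, K2CO3, acetone, reflux
Reagents that add atoms: dimethyl sulfate, COS(=O)(=O)OC
Why: Williamson-type O-methylation of three strongly acidic, chelated hydroxyls with a hard methylating agent; every ring carbon is substituted, so C-methylation would cost the aromaticity and should not compete.

Step 6
Reactants: 8 2,4,6-trimethoxybenzene-1,3,5-tricarbaldehyde; 9 2-bromo-3-methylbut-1-ene
Product: 11 rac-5-(1-hydroxy-3-methyl-2-methylidenebutyl)-2,4,6-trimethoxybenzene-1,3-dicarbaldehyde, via (3-methylbut-1-en-2-yl)magnesium bromide 10 (not isolated)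
Conditions: 9, Mg, THF, 40 °C; then slow addition to 8 (2 equiv), THF, −78 °C; then H2O
Reagents that add atoms: none
Why: Alkenyl Grignard formation and 1,2-addition to one of three equivalent, hindered formyl groups, where inverse addition to an excess of 8 at low temperature should favour the mono-adduct and unreacted 8 is recovered; the carbinol centre is racemic and is lost in step 7.

Step 7
Reactants: 6 1-(4-hydroxy-2,6-dimethoxyphenyl)-3-methylbutan-1-one; 11 rac-5-(1-hydroxy-3-methyl-2-methylidenebutyl)-2,4,6-trimethoxybenzene-1,3-dicarbaldehyde
Product: 12 5-[(1E)-2-{[6-hydroxy-2,4-dimethoxy-3-(3-methylbutanoyl)phenyl]methyl}-3-methylbut-1-en-1-yl]-2,4,6-trimethoxybenzene-1,3-dicarbaldehyde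
Conditions: Sc(OTf)3 (5 mol %), 6 (2 equiv), MeNO2, −20 → 0 °C
Reagents that add atoms: none
Why: Friedel–Crafts allylation with allylic transposition (SN1′), in which Sc(OTf)3 ionises the benzylic and allylic alcohol and the ring-A carbon ortho to the free OH (also ortho and para to the two OMe groups) attacks the unhindered CH2 terminus of the allyl cation to give the conjugated styrene with ring B anti to the bulkier isopropyl group, while the catalytic, cold conditions should leave the less basic product alkene unprotonated.

Step 8
Reactants: 12 5-[(1E)-2-{[6-hydroxy-2,4-dimethoxy-3-(3-methylbutanoyl)phenyl]methyl}-3-methylbut-1-en-1-yl]-2,4,6-trimethoxybenzene-1,3-dicarbaldehyde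
Product: 13 5-[(2R,3S)-5,7-dimethoxy-6-(3-methylbutanoyl)-3-(propan-2-yl)-3,4-dihydro-2H-chromen-2-yl]-2,4,6-trimethoxybenzene-1,3-dicarbaldehyde
Conditions: imidodiphosphorimidate acid HN[P(=NSO2CF3)(O2C20H10Ar2)]2 built on 3,3′-Ar2-BINOL, Ar = 3,5-(CF3)2C6H3 (IDPi, 5 mol %, whichever enantiomer leads to the (2R,3S)-product), CHCl3, 4 Å MS, 0 °C → rt; then Et3N
Reagents that add atoms: none
Why: Proposed new method: the confined acid should deliver its proton to C3 of the E-styrene inside the chiral pocket, giving a contact ion pair whose C2 benzylic cation is stabilised by the 2′-, 4′- and 6′-oxygens of ring B, and the C8a phenol oxygen then forms the O1–C2 bond and closes ring C by 6-endo-trig attack. The closest known reaction type is the imidodiphosphorimidate-catalysed asymmetric intramolecular hydroalkoxylation of alkenes, read together with the achiral acid-mediated closure of ortho-cinnamylphenols to flavans; a phenol adding across a trisubstituted styrene with the stereocentre set by C-protonation has not been shown. C3 (S) is set by the catalyst choosing the Re face of C3 for protonation, and C2 (R) follows from anti capture across the E-alkene, which places ring B and isopropyl trans; because C2 can re-ionise, it should also settle in the more stable 2,3-trans arrangement without C3 being touched. The step needs protonation at C3 and not at C2 (which would give a tertiary cation and, by 5-exo closure, a dihydrobenzofuran) and one alkene face over the other: the three ring-B oxygens make C2 the better cation site, the catalyst supplies the face selection, and the two formyl groups keep the cation short-lived enough to stay paired with the chiral anion. Since the C5 and C7 oxygens are methylated, the C8a–OH is the only nucleophile and only the 6-acyl chroman can form; the amine quench is there to stop re-ionisation and elimination from eroding C3.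

Step 9
Reactants: 13 5-[(2R,3S)-5,7-dimethoxy-6-(3-methylbutanoyl)-3-(propan-2-yl)-3,4-dihydro-2H-chromen-2-yl]-2,4,6-trimethoxybenzene-1,3-dicarbaldehyde
Product: 14 5-[(2R,3S)-5,7-dihydroxy-6-(3-methylbutanoyl)-3-(propan-2-yl)-3,4-dihydro-2H-chromen-2-yl]-2,4,6-trihydroxybenzene-1,3-dicarbaldehyde (target)
Conditions: BBr3 (10 equiv), CH2Cl2, −78 → 0 °C; then ice-water
Reagents that add atoms: none
Why: Lewis-acid cleavage of aryl methyl ethers, for which BBr3 is chosen because five ethers face only three carbonyl groups and purely chelation-driven cleavage would be expected to stop short; the boron-complexed carbonyls make both rings electron-poor, which should disfavour ionisation of the C2–O1 bond, and neither stereocentre has a pathway to change.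

**Compound list**
1 | 4-hydroxy-2,6-dimethoxybenzaldehyde | O=Cc1c(OC)cc(O)cc1OC | starting material
2 | 4-[(tert-butyldimethylsilyl)oxy]-2,6-dimethoxybenzaldehyde | O=Cc1c(OC)cc(O[Si](C)(C)C(C)(C)C)cc1OC | intermediate
3 | isobutylmagnesium bromide | CC(C)C[Mg]Br | starting material
4 | rac-1-{4-[(tert-butyldimethylsilyl)oxy]-2,6-dimethoxyphenyl}-3-methylbutan-1-ol | CC(C)CC(O)c1c(OC)cc(O[Si](C)(C)C(C)(C)C)cc1OC | intermediate
5 | 1-{4-[(tert-butyldimethylsilyl)oxy]-2,6-dimethoxyphenyl}-3-methylbutan-1-one | CC(C)CC(=O)c1c(OC)cc(O[Si](C)(C)C(C)(C)C)cc1OC | intermediate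
6 | 1-(4-hydroxy-2,6-dimethoxyphenyl)-3-methylbutan-1-one | CC(C)CC(=O)c1c(OC)cc(O)cc1OC | intermediate
7 | triformylphloroglucinol | O=Cc1c(O)c(C=O)c(O)c(C=O)c1O | starting material
8 | 2,4,6-trimethoxybenzene-1,3,5-tricarbaldehyde | O=Cc1c(OC)c(C=O)c(OC)c(C=O)c1OC | intermediate
9 | 2-bromo-3-methylbut-1-ene | C=C(Br)C(C)C | starting material
10 | (3-methylbut-1-en-2-yl)magnesium bromide | C=C([Mg]Br)C(C)C | intermediate
11 | rac-5-(1-hydroxy-3-methyl-2-methylidenebutyl)-2,4,6-trimethoxybenzene-1,3-dicarbaldehyde | C=C(C(C)C)C(O)c1c(OC)c(C=O)c(OC)c(C=O)c1OC | intermediate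
12 | 5-[(1E)-2-{[6-hydroxy-2,4-dimethoxy-3-(3-methylbutanoyl)phenyl]methyl}-3-methylbut-1-en-1-yl]-2,4,6-trimethoxybenzene-1,3-dicarbaldehyde | CC(C)CC(=O)c1c(OC)cc(O)c(c1OC)C/C(C(C)C)=C\c1c(OC)c(C=O)c(OC)c(C=O)c1OC | intermediate
13 | 5-[(2R,3S)-5,7-dimethoxy-6-(3-methylbutanoyl)-3-(propan-2-yl)-3,4-dihydro-2H-chromen-2-yl]-2,4,6-trimethoxybenzene-1,3-dicarbaldehyde | CC(C)CC(=O)c1c(OC)cc2c(c1OC)C[C@@H](C(C)C)[C@H](c1c(OC)c(C=O)c(OC)c(C=O)c1OC)O2 | intermediate
14 | 5-[(2R,3S)-5,7-dihydroxy-6-(3-methylbutanoyl)-3-(propan-2-yl)-3,4-dihydro-2H-chromen-2-yl]-2,4,6-trihydroxybenzene-1,3-dicarbaldehyde | CC(C)CC(=O)c1c(O)cc2c(c1O)C[C@@H](C(C)C)[C@H](c1c(O)c(C=O)c(O)c(C=O)c1O)O2 | target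

**Step count**
Total: 9 steps. Longest linear sequence: 7 steps (steps 1, 2, 3, 4, 7, 8, 9 from compound 1).

**Steps most likely to fail**

Step 8 (proposed new method). The proton may go to C2 instead of C3, giving a tertiary cation and 5-exo closure. The face selection inside the pocket may be poor for so large a substrate. The three carbonyl groups may tie up the acid, so that only a slow, unselective background closure runs. Prolonged exposure may erode C3 by re-ionisation and elimination. Fallback with known chemistry, setting out from 12: an achiral strong acid (TfOH, 10 mol %, CH2Cl2, 0 °C) effects the known closure of an ortho-cinnamylphenol to a flavan under thermodynamic control and should give the racemic 2,3-trans penta-O-methyl chroman F1. Preparative HPLC on a chiral stationary phase (cellulose tris(3,5-dimethylphenylcarbamate)) then separates the enantiomers, and the (2R,3S)-enantiomer is compound 13, where the route is rejoined.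

Step 7. Under the Lewis acid the newly formed phenol may be protonated at its own styrene and close ring C without stereocontrol. O-allylation or a second allylation at the other free ring-A carbon may compete. The alkene may form as an E/Z mixture. Fallback, setting out from silyl ether 5 and alcohol 11: the same Sc(OTf)3-catalysed allylation is run on 5, whose masked oxygen can neither be alkylated nor close a ring, and should give 5-[(1E)-2-({6-[(tert-butyldimethylsilyl)oxy]-2,4-dimethoxy-3-(3-methylbutanoyl)phenyl}methyl)-3-methylbut-1-en-1-yl]-2,4,6-trimethoxybenzene-1,3-dicarbaldehyde F2. Buffered fluoride (n-Bu4NF, AcOH, THF, 0 °C) then frees the phenol without acid and returns to the route at 12.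

Step 9. The two ethers that have no free carbonyl partner may cleave sluggishly. The Lewis acid may ionise the C2–O1 bond, after which ring C could re-close through the C5 oxygen (placing the acyl group at C8) or the compound could lose material by elimination. Formyl groups may be brominated. Fallback, setting out from 13 and arriving directly at 14: nucleophilic demethylation by sodium ethanethiolate (DMF, 110 °C, then dilute HCl) attacks the methyl carbons by SN2 under basic conditions where no Lewis acid can ionise C2–O1. All five ethers are ortho or para to a carbonyl group and so release stabilised phenoxides, and these vinylogous carboxylates are poor donors for base-induced ring opening.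

**Further compounds**
F1 | step 8 | rac-(2R*,3S*)-5-[5,7-dimethoxy-6-(3-methylbutanoyl)-3-(propan-2-yl)-3,4-dihydro-2H-chromen-2-yl]-2,4,6-trimethoxybenzene-1,3-dicarbaldehyde (racemate, both enantiomers written) | CC(C)CC(=O)c1c(OC)cc2c(c1OC)C[C@@H](C(C)C)[C@H](c1c(OC)c(C=O)c(OC)c(C=O)c1OC)O2.CC(C)CC(=O)c1c(OC)cc2c(c1OC)C[C@H](C(C)C)[C@@H](c1c(OC)c(C=O)c(OC)c(C=O)c1OC)O2
F2 | step 7 | 5-[(1E)-2-({6-[(tert-butyldimethylsilyl)oxy]-2,4-dimethoxy-3-(3-methylbutanoyl)phenyl}methyl)-3-methylbut-1-en-1-yl]-2,4,6-trimethoxybenzene-1,3-dicarbaldehyde | CC(C)CC(=O)c1c(OC)cc(O[Si](C)(C)C(C)(C)C)c(c1OC)C/C(C(C)C)=C\c1c(OC)c(C=O)c(OC)c(C=O)c1OC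
F0 | step 9 | none | none
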